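## Structural features

The target is a biflavonoid made of two C15 units that share one aryl–aryl bond: a (2S)-5,7-dihydroxyflavanone (rings A and C, with ring B on C2) and a 5,7,4'-trihydroxyflavone, joined from C3' of ring B (ortho to the 4'-hydroxyl) to C8'' of the flavone. The only stereocentre is C2, a benzylic carbon that carries the ring oxygen O1 and lies next to the C3 methylene and, one atom further, the C4 ketone. It has no stereogenic neighbour, so its configuration must come from a reagent or catalyst. In the flavanone this centre is fragile: base opens ring C by retro-oxa-Michael reaction to an achiral 2'-hydroxychalcone, and the para oxygen of ring B makes the C2–O1 bond easy to ionise. The biaryl bond C3'–C8'' has three ortho substituents (the oxygens on C4' and C7'' and the ring carbon C8a'' bearing O1''), so it is hard to forge and rotates slowly, although it is not a stereogenic element of the target. Six phenols must be masked and released at the end; the 8-aryl-5-hydroxyflavone can rearrange to its 6-aryl isomer in hot strong acid, and the flavone enone is a latent acceptor for hydride and carbon nucleophiles. The real difficulty is to fix C2 late, in a large and crowded molecule, without passing through a flavanone or chalcone that can racemise. The key step exploits the fact that O1 of ring C bridges C2 and the aromatic carbon C8a: ring C can be closed at the aryl C8a–O1 bond from a C2 carbinol made by ketone reduction, while C4 is kept as an alcohol so that no carbonyl stands β to the ring oxygen.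

## Logic of the disconnections

17 from 16. The six O–CH2 acetal bonds are cut last. All phenols stay masked through base, hydride, palladium, copper and oxidant, and the polar hexaphenol appears only once. The forward step must use acid mild enough to leave C2 and the 8-aryl flavone untouched.

16 from 15. The C4 carbonyl is traced back to a C4 carbinol (C–H and O–H restored). This keeps the racemisation-prone flavanone out of every basic or hot step; the cost is one oxidation. The forward step needs a neutral oxidant that leaves acetals and the C2–O1 bond alone.

15 from 14. The aryl ether bond C8a–O1 of ring C is cut. This turns the heterocycle into an open 1,3-diol with an ortho bromide on ring A and moves the stereochemical problem from a ring closure to a ketone reduction. The forward step must join the C2 hydroxyl to C8a without breaking the carbinol C–O bond and without touching the second hydroxyl.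

14 from 12 (through 13). The two carbinol C–H bonds are cut, giving a 1,3-diketone. The only stereocentre that matters (future C2) then comes from a catalyst-controlled hydride transfer to an aryl ketone. The forward step must reduce the ketone next to ring B with high facial selectivity; the configuration next to ring A is irrelevant because step 11 destroys it.

12 from 10 and 7 (through 11). The C2–C3 bond (flavanone numbering) is cut between the methyl carbon of 10 and the ester carbonyl of 7. This is the convergent union of ring A with the complete biaryl half. The forward step needs an enolate that attacks the ester and not the flavone enone, and enough base to hold the product as its enolate.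

7 from 3 and 6. The biaryl bond C3'–C8'' is cut. Each half is a simple monocyclic or bicyclic arene, and the hindered bond is made before any stereocentre exists. The forward step needs a catalyst able to build a tri-ortho-substituted biaryl in the presence of a methyl ester.

3 from 2, and 2 from 1. The C8''–I bond and then three O–CH2 bonds are cut, leading back to a purchasable flavone. The gain is that the whole flavone skeleton is bought. The forward halogenation must choose C8'' over C6'' under conditions that keep the acetals.

6 from 5, and 5 from 4. The C–B bond and one O–CH2 bond are cut, leading to a commercial bromophenol ester. The forward borylation must tolerate ester and acetal.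

10 from 9, and 9 from 8. Two O–CH2 bonds and then the aryl–acyl bond are cut, leading to a commercial bromoresorcinol. The forward acylation must go to the ring position between bromine and hydroxyl, not between the two hydroxyls.

## Other disconnections considered

Alternative 1: The cut is the C4a''–C5'' bond of flavone ring A, which is grown onto a preformed 2-aryl-4-pyranone. In the forward sense, heating the tert-butyl β-keto ester A1 would expel tert-butanol; the acylketene would enolise to a dienylketene, and a 6π electrocyclisation followed by tautomerisation would give the 8-aryl-5,7-dihydroxyflavone A2.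
- In favour: the C8''–C3' bond already exists in A1 as a bond from an sp3 carbon to ring B, so no hindered cross-coupling is needed. The position of the aryl group on ring A is fixed by construction. On this point of regiocontrol the alternative is better than the chosen plan, which relies on the innate selectivity of an aromatic substitution. The step is thermal and reagent-free.
- Against: it solves only the achiral half. The aryl bromide of A2 would still have to be turned into the whole flavanone unit with its stereocentre. A2 carries two methyl ethers whose removal needs conditions unfriendly to a flavanone. The ketene can dimerise or be trapped, and A1 itself takes several steps.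
- Comparison: on structure it equals the chosen plan in delivering an 8-aryl flavone and is better in regiochemical certainty. On mechanism it is elegant but has no stereochemical content. On step economy it is worse, because the flavone half can be bought as 1 and functionalised in two steps.

Alternative 2: The cut removes three bonds of the flavone pyranone: C8a''–O1'', C4a''–C4'' and O1''–C2''. In the forward sense CsF would release an aryne from the silylaryl triflate A3. The carboxylate of the arylpropiolic acid A4 would add at C8a'', the aryl anion would take the acyl group onto C4a'', and the phenoxide would close 6-endo-dig onto the ynone to give the flavone A5.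
- In favour: three bonds and one ring form in one flask, and ring B arrives with a protected aldehyde. In bonds formed per operation it is better than anything in the chosen plan.
- Against: the aryne is unsymmetrical and fully substituted. The C5'' methoxy group directs the nucleophile to C8a'' as needed, but that carbon sits next to the bulky aryl group, so the regiochemistry rests on a balance of opposing effects. A 5-exo-dig closure to an aurone can compete. A3 already contains the hindered biaryl, so the difficult C3'–C8'' bond must be made anyway. Four methyl ethers would need harsh removal, and C2 is not addressed.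
- Comparison: on structure it targets the half that is purchasable. On mechanism its selectivity is less secure than the ring-size control of the chosen key step. On step economy it is worse overall, and equal at best if A3 were short to make.

Alternative 3: The cut is O1–C2 of flavanone ring C, the same ring as in the chosen plan but the other bond to O1. In the forward sense a bifunctional cinchona thiourea would bind the β-keto ester of A6 and deprotonate its 2'-phenol, which adds 6-endo-trig to the benzylic alkene carbon. TsOH would then cleave the tert-butyl ester and decarboxylate to the hexabenzyl flavanone A7, and hydrogenolysis would finish.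
- In favour: C2 is set catalytically with C4 already a ketone, so no reduction and re-oxidation are needed. After fragment union this is about two steps shorter, so it is better than the chosen plan on step economy. It is metal-free in the key step and ends with a neutral deprotection.
- Against: the bond it forms is the one whose reverse reaction racemises flavanones, and A7 must survive hot sulfonic acid with a para-oxygenated ring B. Face selection depends on hydrogen bonds in a catalyst pocket that must accept the ortho flavonyl substituent and the 6'-benzyloxy group, so the selectivity is less predictable and cannot be repaired later. Hydrogenolysis could also cut the benzylic C2–O1 bond or saturate the flavone alkene.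
- Comparison: on structure both plans close ring C, but the alternative does so at the labile bond. On mechanism the chosen plan fixes C2 by hydride transfer to an aryl ketone, a very general reaction, and never again breaks a bond at C2.

Key step: step 10

Remark: apigenin (1) is taken as a purchasable starting material. Flavanone atoms are numbered C2, C3, C4, C4a–C8a and 1'–6'; flavone atoms carry double primes. The (1S,3S) anti diol 14 maps with retention onto the 2,4-cis (2S,4S) alcohol 15, and C2 stays S up to 17 because O > aryl > CH2 > H holds throughout. The (S,S) ruthenium catalyst is assumed to reduce each aryl ketone with the facial sense known for acetophenone.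

Abbreviations in names: MOM = methoxymethyl; "MOM3-apigenin-8-yl" = 5,7-bis(methoxymethoxy)-2-[4-(methoxymethoxy)phenyl]-4-oxo-4H-chromen-8-yl.

## Route

Step 1
Reactants: 1 apigenin (5,7-dihydroxy-2-(4-hydroxyphenyl)-4H-chromen-4-one)
Product: 2 5,7-bis(methoxymethoxy)-2-[4-(methoxymethoxy)phenyl]-4H-chromen-4-one
Conditions: NaH (3.6 equiv), MOMCl (4 equiv), DMF, 0 °C → rt
Reagents that add atoms: chloromethyl methyl ether, COCCl
Why: Williamson-type O-alkylation of all three phenoxides; NaH is used because the 5-hydroxyl is hydrogen-bonded to the C4 carbonyl and does not react under amine bases. MOM ethers survive base, hydride, palladium and copper and leave under mild acid at the end.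

Step 2
Reactants: 2 5,7-bis(methoxymethoxy)-2-[4-(methoxymethoxy)phenyl]-4H-chromen-4-one
Product: 3 8-iodo-5,7-bis(methoxymethoxy)-2-[4-(methoxymethoxy)phenyl]-4H-chromen-4-one
Conditions: NIS (1.1 equiv), DMF, rt, dark
Reagents that add atoms: N-iodosuccinimide, O=C1CCC(=O)N1I
Why: Electrophilic aromatic iodination; with the 5-oxygen alkylated there is no chelated phenol to steer attack to C6'', and C8'' (para to the 5-oxygen, ortho to the 7-oxygen and to O1'') is the position at which 5,7-dialkoxyflavones are known to be halogenated. Neutral NIS in DMF avoids acid that would strip the 5-O-MOM group.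

Step 3
Reactants: 4 methyl 3-bromo-4-hydroxybenzoate
Product: 5 methyl 3-bromo-4-(methoxymethoxy)benzoate
Conditions: MOMCl, iPr2NEt, CH2Cl2, 0 °C → rt
Reagents that add atoms: chloromethyl methyl ether, COCCl
Why: O-alkylation of an acidic, unchelated phenol under amine base; the methyl ester is untouched.

Step 4
Reactants: 5 methyl 3-bromo-4-(methoxymethoxy)benzoate
Product: 6 methyl 4-(methoxymethoxy)-3-(4,4,5,5-tetramethyl-1,3,2-dioxaborolan-2-yl)benzoate
Conditions: B2pin2, Pd(dppf)Cl2 (3 mol %), KOAc, 1,4-dioxane, 90 °C
Reagents that add atoms: bis(pinacolato)diboron, CC1(C)OB(OC1(C)C)B1OC(C)(C)C(C)(C)O1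
Why: Miyaura borylation; acetate activates the aryl palladium bromide for transmetalation with the diboron and is too weak a base to trigger biaryl homocoupling. Ester and acetal are compatible.

Step 5
Reactants: 3 8-iodo-5,7-bis(methoxymethoxy)-2-[4-(methoxymethoxy)phenyl]-4H-chromen-4-one; 6 methyl 4-(methoxymethoxy)-3-(4,4,5,5-tetramethyl-1,3,2-dioxaborolan-2-yl)benzoate
Product: 7 methyl 4-(methoxymethoxy)-3-(MOM3-apigenin-8-yl)benzoate
Conditions: Pd(OAc)2 (5 mol %), SPhos (10 mol %), K3PO4, toluene–H2O (10:1), 90 °C
Reagents that add atoms: none
Why: Suzuki–Miyaura coupling forming the C3'–C8'' bond; the bulky, electron-rich dialkylbiarylphosphine is the standard answer to tri-ortho-substituted biaryls. The iodide is the only halide present, and phosphate is mild enough for the methyl ester.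

Step 6
Reactants: 8 5-bromoresorcinol (5-bromobenzene-1,3-diol)
Product: 9 1-(2-bromo-4,6-dihydroxyphenyl)ethan-1-one
Conditions: AcOH, BF3·OEt2, 90 °C; then H2O
Reagents that add atoms: acetic acid, CC(=O)O
Why: Friedel–Crafts C-acylation of a resorcinol (Nencki type); attack goes para to one hydroxyl and ortho to the other, here at the carbon between hydroxyl and bromine, as in the acylation of orcinol. The position between the two hydroxyls is the disfavoured one.

Step 7
Reactants: 9 1-(2-bromo-4,6-dihydroxyphenyl)ethan-1-one
Product: 10 1-[2-bromo-4,6-bis(methoxymethoxy)phenyl]ethan-1-one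
Conditions: NaH (2.2 equiv), MOMCl (2.5 equiv), DMF, 0 °C → rt
Reagents that add atoms: chloromethyl methyl ether, COCCl
Why: Williamson-type O-alkylation; both phenoxides are formed before the chloride is added so that the ortho hydroxyl hydrogen-bonded to the acetyl group also reacts. Limiting the base to the two phenols avoids enolate alkylation.

Step 8
Reactants: 10 1-[2-bromo-4,6-bis(methoxymethoxy)phenyl]ethan-1-one; 7 methyl 4-(methoxymethoxy)-3-(MOM3-apigenin-8-yl)benzoate
Product: 12 1-[2-bromo-4,6-bis(methoxymethoxy)phenyl]-3-[4-(methoxymethoxy)-3-(MOM3-apigenin-8-yl)phenyl]propane-1,3-dione, via lithium enolate 11 (not isolated)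
Conditions: LiN(SiMe3)2 (3 equiv), THF, −78 °C; then 7, −78 → 25 °C; AcOH quench
Reagents that add atoms: none
Why: Crossed Claisen condensation; the lithium enolate of the di-ortho-substituted methyl ketone cannot easily self-condense and acylates the non-enolisable benzoate, and excess amide base holds the product as its enolate and drives the equilibrium. The 2-aryl flavone is a vinylogous ester and a poor Michael acceptor, so the ester carbonyl should be the site of attack.

Step 9
Reactants: 12 1-[2-bromo-4,6-bis(methoxymethoxy)phenyl]-3-[4-(methoxymethoxy)-3-(MOM3-apigenin-8-yl)phenyl]propane-1,3-dione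
Product: 14 (1S,3S)-1-[2-bromo-4,6-bis(methoxymethoxy)phenyl]-3-[4-(methoxymethoxy)-3-(MOM3-apigenin-8-yl)phenyl]propane-1,3-diol, via (3S)-hydroxy ketone 13 (not isolated)
Conditions: RuCl(p-cymene)[(S,S)-TsDPEN] (5 mol %), HCO2H–Et3N (1:1), DMF, 40 °C
Reagents that add atoms: none
Why: Noyori–Ikariya asymmetric transfer hydrogenation; the Ru–H/N–H pair delivers hydride and proton to the Re face of each aryl ketone, first at the unhindered carbonyl next to ring B (giving 13 and the future C2 as S by catalyst control), then at the hindered carbonyl next to ring A to give the anti diol. The amine-rich formate medium spares the acetals, and any shortfall in control at the ring A carbinol is harmless because that centre is oxidised in step 11.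

Step 10
Reactants: 14 (1S,3S)-1-[2-bromo-4,6-bis(methoxymethoxy)phenyl]-3-[4-(methoxymethoxy)-3-(MOM3-apigenin-8-yl)phenyl]propane-1,3-diol
Product: 15 (2S,4S)-5,7-bis(methoxymethoxy)-2-[4-(methoxymethoxy)-3-(MOM3-apigenin-8-yl)phenyl]-3,4-dihydro-2H-chromen-4-ol (2,4-cis flavan-4-ol)
Conditions: CuI (20 mol %), 1,10-phenanthroline (40 mol %), Cs2CO3 (2 equiv), toluene (0.05 M, degassed, Ar), 110 °C
Reagents that add atoms: none
Why: Cs2CO3 converts the hydroxyl on the future C2 into a phenanthroline-bound monovalent copper alkoxide; the ortho C–Br bond adds oxidatively to give a trivalent aryl copper alkoxide held in a seven-membered chelate, and reductive elimination forms C8a–O1 and returns monovalent copper. The closest known reaction is the Ullmann-type coupling of aliphatic alcohols with aryl halides, whose intramolecular form gives chromans and 2-arylchromans from secondary alcohols. Ring C closes as a six-membered ring by attack of oxygen on the aryl carbon, formally a 6-exo-trig closure with respect to the departing bromide. No stereocentre is created: the C–O bond of the carbinol is a spectator, so C2 is carried over with retention, and C4 is untouched, which makes the anti diol the 2,4-cis alcohol. Chemoselectivity between the two hydroxyls is set by ring size, since the alkoxide next to ring A could only form a four-membered ring. Dilution disfavours intermolecular etherification, and copper offers no easy β-hydride elimination that could erode the carbinol. Strict exclusion of oxygen is required, because copper–phenanthroline with air can oxidise benzylic alcohols and a C4 ketone at this stage would open a retro-aldol path.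

Step 11
Reactants: 15 (2S,4S)-5,7-bis(methoxymethoxy)-2-[4-(methoxymethoxy)-3-(MOM3-apigenin-8-yl)phenyl]-3,4-dihydro-2H-chromen-4-ol
Product: 16 (2S)-5,7-bis(methoxymethoxy)-2-[4-(methoxymethoxy)-3-(MOM3-apigenin-8-yl)phenyl]-2,3-dihydro-4H-chromen-4-one
Conditions: Dess–Martin periodinane (1.3 equiv), NaHCO3, CH2Cl2, 0 °C → rt
Reagents that add atoms: none
Why: Dess–Martin oxidation of the benzylic secondary alcohol by ligand exchange at iodine and internal deprotonation; the bicarbonate-buffered, near-neutral medium avoids acid (acetals) and base (retro-oxa-Michael), so C2 is not at risk. The transient C4 stereocentre disappears here.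

Step 12
Reactants: 16 (2S)-5,7-bis(methoxymethoxy)-2-[4-(methoxymethoxy)-3-(MOM3-apigenin-8-yl)phenyl]-2,3-dihydro-4H-chromen-4-one
Product: 17 (2S)-5,7-dihydroxy-2-{4-hydroxy-3-[5,7-dihydroxy-2-(4-hydroxyphenyl)-4-oxo-4H-chromen-8-yl]phenyl}-2,3-dihydro-4H-chromen-4-one (the target)
Conditions: HCl (3 M), MeOH–THF, 40 °C
Reagents that add atoms: none
Why: Acid-catalysed acetal exchange cleaves all six aryl MOM ethers to dimethoxymethane. Flavanones are labile to base but not to dilute acid at moderate temperature, and these conditions are far below those that isomerise 8-aryl-5-hydroxyflavones.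

## Compound list

1 | apigenin, 5,7-dihydroxy-2-(4-hydroxyphenyl)-4H-chromen-4-one | O=c1cc(-c2ccc(O)cc2)oc2cc(O)cc(O)c12 | starting material
2 | 5,7-bis(methoxymethoxy)-2-[4-(methoxymethoxy)phenyl]-4H-chromen-4-one | COCOc1ccc(-c2cc(=O)c3c(OCOC)cc(OCOC)cc3o2)cc1 | intermediate
3 | 8-iodo-5,7-bis(methoxymethoxy)-2-[4-(methoxymethoxy)phenyl]-4H-chromen-4-one | COCOc1ccc(-c2cc(=O)c3c(OCOC)cc(OCOC)c(I)c3o2)cc1 | intermediate
4 | methyl 3-bromo-4-hydroxybenzoate | COC(=O)c1ccc(O)c(Br)c1 | starting material
5 | methyl 3-bromo-4-(methoxymethoxy)benzoate | COC(=O)c1ccc(OCOC)c(Br)c1 | intermediate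
6 | methyl 4-(methoxymethoxy)-3-(4,4,5,5-tetramethyl-1,3,2-dioxaborolan-2-yl)benzoate | COC(=O)c1ccc(OCOC)c(B2OC(C)(C)C(C)(C)O2)c1 | intermediate
7 | methyl 4-(methoxymethoxy)-3-{5,7-bis(methoxymethoxy)-2-[4-(methoxymethoxy)phenyl]-4-oxo-4H-chromen-8-yl}benzoate | COC(=O)c1ccc(OCOC)c(-c2c(OCOC)cc(OCOC)c3c(=O)cc(-c4ccc(OCOC)cc4)oc23)c1 | intermediate
8 | 5-bromoresorcinol, 5-bromobenzene-1,3-diol | Oc1cc(O)cc(Br)c1 | starting material
9 | 1-(2-bromo-4,6-dihydroxyphenyl)ethan-1-one | CC(=O)c1c(O)cc(O)cc1Br | intermediate
10 | 1-[2-bromo-4,6-bis(methoxymethoxy)phenyl]ethan-1-one | CC(=O)c1c(Br)cc(OCOC)cc1OCOC | intermediate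
11 | lithium 1-[2-bromo-4,6-bis(methoxymethoxy)phenyl]ethen-1-olate (lithium enolate of 10, not isolated) | [Li+].[O-]C(=C)c1c(Br)cc(OCOC)cc1OCOC | intermediate
12 | 1-[2-bromo-4,6-bis(methoxymethoxy)phenyl]-3-[4-(methoxymethoxy)-3-(MOM3-apigenin-8-yl)phenyl]propane-1,3-dione (drawn as the diketone; largely enolised) | O=C(CC(=O)c1ccc(OCOC)c(-c2c(OCOC)cc(OCOC)c3c(=O)cc(-c4ccc(OCOC)cc4)oc23)c1)c1c(Br)cc(OCOC)cc1OCOC | intermediate
13 | (3S)-1-[2-bromo-4,6-bis(methoxymethoxy)phenyl]-3-hydroxy-3-[4-(methoxymethoxy)-3-(MOM3-apigenin-8-yl)phenyl]propan-1-one (not isolated) | O=C(C[C@@H](c1ccc(OCOC)c(-c2c(OCOC)cc(OCOC)c3c(=O)cc(-c4ccc(OCOC)cc4)oc23)c1)O)c1c(Br)cc(OCOC)cc1OCOC | intermediate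
14 | (1S,3S)-1-[2-bromo-4,6-bis(methoxymethoxy)phenyl]-3-[4-(methoxymethoxy)-3-(MOM3-apigenin-8-yl)phenyl]propane-1,3-diol (anti) | O[C@@H](C[C@@H](c1ccc(OCOC)c(-c2c(OCOC)cc(OCOC)c3c(=O)cc(-c4ccc(OCOC)cc4)oc23)c1)O)c1c(Br)cc(OCOC)cc1OCOC | intermediate
15 | (2S,4S)-5,7-bis(methoxymethoxy)-2-[4-(methoxymethoxy)-3-(MOM3-apigenin-8-yl)phenyl]-3,4-dihydro-2H-chromen-4-ol (2,4-cis) | O[C@H]1C[C@@H](c2ccc(OCOC)c(-c3c(OCOC)cc(OCOC)c4c(=O)cc(-c5ccc(OCOC)cc5)oc34)c2)Oc2cc(OCOC)cc(OCOC)c21 | intermediate
16 | (2S)-5,7-bis(methoxymethoxy)-2-[4-(methoxymethoxy)-3-(MOM3-apigenin-8-yl)phenyl]-2,3-dihydro-4H-chromen-4-one | O=C1C[C@@H](c2ccc(OCOC)c(-c3c(OCOC)cc(OCOC)c4c(=O)cc(-c5ccc(OCOC)cc5)oc34)c2)Oc2cc(OCOC)cc(OCOC)c21 | intermediate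
17 | (2S)-5,7-dihydroxy-2-{4-hydroxy-3-[5,7-dihydroxy-2-(4-hydroxyphenyl)-4-oxo-4H-chromen-8-yl]phenyl}-2,3-dihydro-4H-chromen-4-one | O=C1C[C@@H](c2ccc(O)c(-c3c(O)cc(O)c4c(=O)cc(-c5ccc(O)cc5)oc34)c2)Oc2cc(O)cc(O)c21 | target

## Step count and least certain steps

Total: 12 steps. Longest linear sequence: 8 steps (steps 1, 2, 5, 8, 9, 10, 11, 12 from 1; the branch from 4 through steps 3, 4, 5, 8–12 is equally long).

Step 10 (key step). The most likely failure is slow oxidative addition of the electron-rich, ortho-substituted aryl bromide to the copper alkoxide, leading to incomplete conversion and protodebromination. Copper may also be sequestered by the 1,3-diol as a chelate. Adventitious air would allow copper-mediated oxidation of the benzylic alcohols, followed by retro-aldol loss of C2. The fallback changes metal and mechanism rather than temperature or base. It sets out from 14 and returns at 15: palladium-catalysed intramolecular etherification with Pd(OAc)2 and 2-(di-tert-butylphosphino)-1,1'-binaphthyl, Cs2CO3, toluene, 80 °C. Zerovalent palladium inserts easily into the bromide, and the bulky phosphine forces C–O reductive elimination from divalent palladium ahead of β-hydride elimination. This is a known way to close chromans from secondary alcohols with retention. It makes no new compound (F0).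

Step 9. The most likely failure is stalling after the first reduction, because the second carbonyl is flanked by bromine and a MOM ether and is twisted out of reach of the catalyst. Slower risks are loss of the labile 5''-O-MOM group in the formate medium and conjugate reduction of the flavone. The fallback sets out from 13, isolated from the stalled reaction, and returns at 14. It is a hydroxyl-directed anti reduction with Me4NBH(OAc)3 in MeCN–AcOH at −30 °C (Evans–Saksena), in which the C3 alkoxyborohydride delivers hydride internally and needs no catalyst approach to the hindered ketone. Since this centre is later oxidised, its selectivity is a convenience only. It makes no new compound (F0).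

Step 8. The most likely failure is incomplete C-acylation, because the para-alkoxybenzoate is a weak electrophile and proton transfer quenches the enolate. On warming, conjugate addition of the enolate to the flavone could also begin. The fallback sets out from 7 and returns at 12 with a far more reactive acyl donor used at low temperature. Saponification (LiOH, THF–H2O, rt) gives 4-(methoxymethoxy)-3-(MOM3-apigenin-8-yl)benzoic acid F1. Carbonyldiimidazole in THF converts it into the acyl imidazolide F2. Adding F2 to the preformed enolate 11 (2 equiv, from 10) at −78 °C gives 12.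

Step 2. The most likely failure is sluggish iodination of the carbonyl-deactivated ring A under the neutral conditions the acetals require. The remedy of adding acid would strip the 5''-O-MOM group and then divert attack to C6''; over-iodination is a lesser risk. The fallback sets out from 2 and returns at 7, bypassing 3. NBS in DMF at 0 °C, a stronger electrophile that needs no acid, gives the 8-bromo flavone F3. F3 is then coupled with 6 under the Pd(OAc)2/SPhos conditions of step 5, which accept hindered aryl bromides.

## Further compounds

F0 | step 10 | none | none
F0 | step 9 | none | none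
F1 | step 8 | 4-(methoxymethoxy)-3-{5,7-bis(methoxymethoxy)-2-[4-(methoxymethoxy)phenyl]-4-oxo-4H-chromen-8-yl}benzoic acid | OC(=O)c1ccc(OCOC)c(-c2c(OCOC)cc(OCOC)c3c(=O)cc(-c4ccc(OCOC)cc4)oc23)c1
F2 | step 8 | 1-[4-(methoxymethoxy)-3-(MOM3-apigenin-8-yl)benzoyl]-1H-imidazole | O=C(c1ccc(OCOC)c(-c2c(OCOC)cc(OCOC)c3c(=O)cc(-c4ccc(OCOC)cc4)oc23)c1)n1ccnc1
F3 | step 2 | 8-bromo-5,7-bis(methoxymethoxy)-2-[4-(methoxymethoxy)phenyl]-4H-chromen-4-one | COCOc1ccc(-c2cc(=O)c3c(OCOC)cc(OCOC)c(Br)c3o2)cc1
A1 | alternative 1 | tert-butyl 4-(5-bromo-2-methoxyphenyl)-4-[6-(4-methoxyphenyl)-4-oxo-4H-pyran-2-yl]-3-oxobutanoate | COc1ccc(-c2cc(=O)cc(C(C(=O)CC(=O)OC(C)(C)C)c3cc(Br)ccc3OC)o2)cc1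
A2 | alternative 1 | 8-(5-bromo-2-methoxyphenyl)-5,7-dihydroxy-2-(4-methoxyphenyl)chromen-4-one | COc1ccc(-c2cc(=O)c3c(O)cc(O)c(-c4cc(Br)ccc4OC)c3o2)cc1
A3 | alternative 2 | 2-[5-(1,3-dioxolan-2-yl)-2-methoxyphenyl]-3,5-dimethoxy-6-(trimethylsilyl)phenyl trifluoromethanesulfonate | COc1cc(OC)c([Si](C)(C)C)c(OS(=O)(=O)C(F)(F)F)c1-c1cc(C2OCCO2)ccc1OC
A4 | alternative 2 | 3-(4-methoxyphenyl)prop-2-ynoic acid | COc1ccc(C#CC(=O)O)cc1
A5 | alternative 2 | 8-[5-(1,3-dioxolan-2-yl)-2-methoxyphenyl]-5,7-dimethoxy-2-(4-methoxyphenyl)chromen-4-one | COc1ccc(-c2cc(=O)c3c(OC)cc(OC)c(-c4cc(C5OCCO5)ccc4OC)c3o2)cc1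
A6 | alternative 3 | tert-butyl 2-[2,4-bis(benzyloxy)-6-hydroxybenzoyl]-3-{4-(benzyloxy)-3-[5,7-bis(benzyloxy)-2-(4-benzyloxyphenyl)-4-oxo-4H-chromen-8-yl]phenyl}prop-2-enoate (alkene geometry as formed) | CC(C)(C)OC(=O)C(=Cc1ccc(OCc2ccccc2)c(-c2c(OCc3ccccc3)cc(OCc3ccccc3)c3c(=O)cc(-c4ccc(OCc5ccccc5)cc4)oc23)c1)C(=O)c1c(O)cc(OCc2ccccc2)cc1OCc1ccccc1
A7 | alternative 3 | hexa-O-benzyl (2S)-target | O=C1C[C@@H](c2ccc(OCc3ccccc3)c(-c3c(OCc4ccccc4)cc(OCc4ccccc4)c4c(=O)cc(-c5ccc(OCc6ccccc6)cc5)oc34)c2)Oc2cc(OCc3ccccc3)cc(OCc3ccccc3)c21
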